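## Structural features

Glabrol (20) is a flavanone: aromatic ring A is fused to the dihydropyranone ring C, which carries the phenyl ring B at C2. Ring A has the 7-hydroxyl and a prenyl (3-methylbut-2-en-1-yl) group at C8, so C4a, C8a, C8 and C7 are four contiguous substituted positions, with the prenyl group wedged between O1 and the phenol oxygen. Ring B has a 4'-hydroxyl flanked by a second prenyl group at C3'. C2 is the only stereocentre, (S) by CIP analysis of the target SMILES (O1 > C1' > C3 > H); it is benzylic, bonded to O1, two atoms from the C4 carbonyl, and has no neighbouring stereocentre to relay from. This is the fragile point: base, or hot acid, opens ring C by retro-oxa-Michael reaction, and re-closure erases the C2 configuration. Each prenyl group sits ortho to a phenol and can cyclise onto it under strong acid; the alkenes also exclude hydrogenolysis, hydroborating boranes and electrophilic oxidants. The real difficulties are therefore an enantiopure C2 that survives to the end and the regiochemistry of the C8 prenyl group, not the carbon skeleton. The key step uses the fact that O1 is an aryl alkyl ether oxygen whose alkyl carbon is C2: ring C can be closed at the O1–C8a aryl bond from a preformed (S) carbinol, with C4 held as a silyl ether so that no carbonyl-acidified C3–H is present under the basic coupling conditions.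

## Logic of the disconnections

**20 from 19.** The two aryl O–CH2 acetal bonds are cut. Both phenols have to be masked through amide bases, organometallic reagents, carbonate at 70 °C and fluoride, and the same acetal group also directs the metalation on ring A. Nothing is gained in skeleton. The forward step must cleave two acetals without protonating the prenyl alkenes or opening ring C.

**19 from 18.** The C4 carbonyl is taken back to a secondary alcohol. A ketone at C4 during the base-mediated ring closure would make C3–H acidic and open the way to retro-aldol cleavage and elimination. The stereochemistry at C4 is irrelevant because both epimers converge. The oxidation must be neutral and leave the alkenes alone.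

**18 from 17.** The O–Si bond at C4 is cut. The silyl ether makes the C4 oxygen unable to bind the metal in the key step. Its removal must spare the acetals, which fluoride does.

**17 from 16.** The O1–C8a bond is cut, opening ring C to an acyclic bromo alcohol. This places the only stereocentre in an open-chain carbinol that can be made by ketone reduction, and it reduces the heterocycle to two arenes on a three-carbon chain. The forward step must form an aryl–oxygen bond from a secondary benzylic alcohol without touching the C2–O or C2–H bonds.

**16 from 15.** The C2–H bond is cut, so the carbinol goes back to a prochiral aryl ketone. The stereocentre then comes from a catalyst rather than from the racemic silyloxy centre nearby. The reduction must be catalyst-controlled for both epimers of 15 and must not hydroborate the prenyl groups or touch the aryl bromide.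

**15 from 14.** The O–Si bond on the ring A carbinol is cut. Silylation differentiates the two oxygens of the chain for good and blocks retro-aldol cleavage.

**14 from 12 and 8 (through 13).** The C3–C4 bond is cut as an aldol. The polarity is chosen so that the C4 oxygen is born as a hydroxyl (silylated at once) and the C2 oxygen as a ketone (reduced enantioselectively). The two oxygens are thus distinguished without any selective protection. The molecule falls into two arenes of equal size. The forward step needs a kinetic crossed aldol, which the non-enolisable aldehyde 8 allows.

**8 from 3 and 4 (through 5, 6 and 7), 3 from 2, 2 from 1.** The bond from the ring carbon between bromine and the protected oxygen to the prenyl CH2 is cut. Phenoxide C-alkylation or electrophilic prenylation of 1 would go to the unhindered ortho position, the future C6 of the flavanone. The ring carbon between the two heteroatoms carries the most acidic hydrogen, so directed metalation puts the prenyl group exactly where C8 requires it. The cost is that the aldehyde must be masked as acetal 3 and the phenol as 2.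

**12 from 10 and 11, 10 from 9.** The ring B aryl–CH2 bond is cut as a cross-coupling at a bromide that already stands ortho to the oxygen. This fixes the regiochemistry without phenol C-alkylation. The enolisable ketone has to survive, which a Stille coupling permits.

## Other disconnections considered

**Alternative 1:** The cut runs through C2–C3 and O1–C8a, with ring A taken back to a dihydro level.

- **Forward key step.** The bis(silyloxy) diene A2 (derived from the prenylated dione A4) would add through its terminal CH2 to the ring B aldehyde A3 under Ti(OiPr)4 and BINOL. Acid would then condense the new hydroxyl onto the ring carbonyl to give A1.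
- **In its favour.** C2–C3, the C2 stereocentre and ring C come from one catalytic asymmetric operation. The C8 prenyl group sits in A4 on the carbon between two carbonyls, where C-alkylation is regiochemically unambiguous. On this point it is the better plan, since the chosen route spends an acetal and a directed metalation on the same problem. It needs no aryl halide and no palladium.
- **Against it here.** Ring A of A1 still has to be dehydrogenated, in a molecule with two prenyl groups, a benzylic C2–H and an enol acetal. The titanium/BINOL dienolate aldol is established for open-chain acetoacetate-type dienes, whereas A2 is cyclic, fully substituted and cross-conjugated. The pivalate calls for basic or reductive removal, which are the conditions that open ring C at C2.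
- **Comparison.** On structure, its key step is richer: two bonds, a ring and a stereocentre against one bond and a ring in step 9. On mechanism, both plans rely on an external chiral catalyst for C2 and are equal in principle; here, however, the stereocentre would have to survive an oxidation and a base-labile deprotection, whereas nothing basic follows step 9. On step economy, the aromatisation and two different deprotections offset the saving, so the count should be about equal.

**Alternative 2:** The cut is the C3=C4 bond of a 4-silyloxy-2H-chromene, preceded by O1–C2.

- **Forward key step.** Phenol A7 would be O-allylated at the branched position with carbonate A8 under iridium–phosphoramidite catalysis to set C2. Enol silylation would give A6, and second-generation Grubbs catalyst would close ring C with loss of ethylene to A5.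
- **In its favour.** Enol ether hydrolysis of A5 would deliver C4 directly at the ketone level, with no reduction–oxidation pair. In redox economy it is better than the chosen plan. No aryl halide is needed and ring A starts from a cheap oxygenation pattern.
- **Against it here.** A6 has four alkenes. The ruthenium carbene could engage the ring B prenyl group or the hindered vinyl group of the dimethylallyl ether. Enol ether metathesis is slow, and ruthenium hydrides formed on catalyst decay can isomerise the allylic ether that carries C2. A5 still lacks the C8 prenyl group, which would have to come from a thermal aromatic Claisen rearrangement of the 7-O-(1,1-dimethylallyl) ether. That step has a C8-versus-C6 regiochemical question and puts thermal stress on C2. The hydrogen-bonded ortho-acyl phenol A7 is a weak nucleophile for the etherification.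
- **Comparison.** On structure, both plans set C2 first and close ring C without touching it: equal. On mechanism, metathesis has to choose among several alkenes, whereas step 9 has a single aryl bromide and a single free hydroxyl. On step economy, it could be one or two steps shorter if the Claisen step were selective.

**Alternative 3:** The cuts are C4–C4a and O1–C8a.

- **Forward key step.** The aryllithium from bromine–lithium exchange of A11 would attack the carbonyl of the (S)-β-lactone A10. The released C2 alkoxide would then displace the ortho fluoride, now activated by the new ketone, to give A9 in one flask.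
- **In its favour.** It is the most convergent of the four plans: two bonds and ring C are formed at the final oxidation level, the stereocentre is carried with retention from a small fragment, and no transition metal is used. In step economy it is clearly better than the chosen plan, which needs silylation, reduction, desilylation and oxidation around its ring closure.
- **Against it here.** The ortho-fluoro aryllithium loses LiF above about −50 °C. 4-Aryl β-lactones decarboxylate and ionise at the benzylic C–O bond. The ketone formed is more electrophilic than the lactone, and the pivalate is a second acyl acceptor. The lactone α-hydrogens can be removed instead. The ring-opened β-alkoxy ketone sits under strongly basic conditions, where retro-aldol cleavage of C2–C3 or E1cB loss of the alkoxide followed by unselective oxa-Michael re-closure would erase C2.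
- **Comparison.** On structure, ring C is closed at the same O1–C8a bond from the same preformed carbinol oxygen: equal. On mechanism, the SNAr closure needs the C4 ketone in place during a basic step, which is exactly what the chosen plan avoids by holding C4 as a silyl ether.

Key step: step 9

Remark on the chemistry: the carbon that becomes C4 is formed racemic in step 6 and is carried as a mixture of epimers in 16, 17 and 18 until step 11 removes it, so the SMILES of these compounds leave that centre open. Compounds 9 and 11 are taken as purchasable. "Prenyl" means 3-methylbut-2-en-1-yl and "MOM" means methoxymethyl.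

## Route

Step 1
Reactants: 1 2-bromo-4-hydroxybenzaldehyde
Product: 2 2-bromo-4-(methoxymethoxy)benzaldehyde
Conditions: MOMCl, i-Pr2NEt, CH2Cl2, 0 °C → rt
Reagents that add atoms: chloromethyl methyl ether, COCCl
Why: O-alkylation of the phenol (MOM acetal formation); the para-formyl group makes the phenol acidic, so the amine base is sufficient. The MOM ether is chosen because it later directs the ring metalation and withstands every basic step.

Step 2
Reactants: 2 2-bromo-4-(methoxymethoxy)benzaldehyde
Product: 3 2-bromo-1-(dimethoxymethyl)-4-(methoxymethoxy)benzene
Conditions: HC(OMe)3, PPTS (cat.), MeOH, rt; then Et3N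
Reagents that add atoms: trimethyl orthoformate, COC(OC)OC; methanol, CO
Why: Acid-catalysed acetalisation, with the orthoformate as methoxy donor and water scavenger. The pyridinium salt is too weak to solvolyse the aryl MOM ether at room temperature, and the acetal masks the aldehyde against the amide base and the aryl-metal species of step 3.

Step 3
Reactants: 3 2-bromo-1-(dimethoxymethyl)-4-(methoxymethoxy)benzene; 4 prenyl bromide (1-bromo-3-methylbut-2-ene)
Product: 8 2-bromo-4-(methoxymethoxy)-3-prenylbenzaldehyde, via aryllithium 5 (not isolated), via arylcopper 6 (not isolated), via prenylated acetal 7 (not isolated)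
Conditions: LDA, THF, −78 °C; CuBr·SMe2, −78 °C; 4, −78 → 0 °C; then 1 M aq. HCl, THF, rt
Reagents that add atoms: water, O
Why: Directed ortho-metalation, copper-mediated allylic substitution, then acetal hydrolysis. The C–H between bromine and the MOM ether of 3 is the most acidic ring position and an amide base does not undergo bromine–lithium exchange; at −78 °C aryllithium 5 should keep its bromide and transmetalate to arylcopper 6, which should attack prenyl bromide at the primary carbon (SN2) to give the linear prenyl group. Dilute aqueous acid should then cleave only the dimethyl acetal of 7, since the aryl MOM ether needs stronger acid.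

Step 4
Reactants: 9 3'-bromo-4'-hydroxyacetophenone
Product: 10 1-[3-bromo-4-(methoxymethoxy)phenyl]ethanone
Conditions: MOMCl, i-Pr2NEt, CH2Cl2, 0 °C → rt
Reagents that add atoms: chloromethyl methyl ether, COCCl
Why: O-alkylation of an acidic para-acyl phenol, as in step 1. The bromide ortho to the oxygen already marks the position of the ring B prenyl group.

Step 5
Reactants: 10 1-[3-bromo-4-(methoxymethoxy)phenyl]ethanone; 11 tributyl(3-methylbut-2-en-1-yl)stannane
Product: 12 1-[4-(methoxymethoxy)-3-prenylphenyl]ethanone
Conditions: Pd(PPh3)4 (5 mol%), DMF, 90 °C
Reagents that add atoms: none
Why: Stille cross-coupling; oxidative addition of zerovalent palladium into the C–Br bond is assisted by the para-acetyl group, and reductive elimination from the allyl palladium intermediate at its less substituted terminus should give the linear prenyl arene. The neutral conditions tolerate the enolisable ketone and the MOM ether.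

Step 6
Reactants: 12 1-[4-(methoxymethoxy)-3-prenylphenyl]ethanone; 8 2-bromo-4-(methoxymethoxy)-3-prenylbenzaldehyde
Product: 14 rac-3-[2-bromo-4-(methoxymethoxy)-3-prenylphenyl]-3-hydroxy-1-[4-(methoxymethoxy)-3-prenylphenyl]propan-1-one, via lithium enolate 13 (not isolated)
Conditions: LDA, THF, −78 °C; then 8, −78 °C; AcOH quench at −78 °C
Reagents that add atoms: none
Why: Directed (crossed) aldol addition of a preformed lithium enolate to a non-enolisable aldehyde; the cold acidic quench should prevent retro-aldol cleavage and dehydration. The new carbinol centre is deliberately racemic because it is oxidised away in step 11.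

Step 7
Reactants: 14 rac-3-[2-bromo-4-(methoxymethoxy)-3-prenylphenyl]-3-hydroxy-1-[4-(methoxymethoxy)-3-prenylphenyl]propan-1-one
Product: 15 rac-3-[2-bromo-4-(methoxymethoxy)-3-prenylphenyl]-3-(tert-butyldimethylsilyloxy)-1-[4-(methoxymethoxy)-3-prenylphenyl]propan-1-one
Conditions: TBSCl, imidazole, DMF, rt
Reagents that add atoms: tert-butyldimethylsilyl chloride, CC(C)(C)[Si](C)(C)Cl
Why: Imidazole-promoted silylation of the secondary benzylic alcohol. It blocks retro-aldol cleavage and ensures that only the oxygen destined to become O1 is free in the key step.

Step 8
Reactants: 15 rac-3-[2-bromo-4-(methoxymethoxy)-3-prenylphenyl]-3-(tert-butyldimethylsilyloxy)-1-[4-(methoxymethoxy)-3-prenylphenyl]propan-1-one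
Product: 16 (1S)-3-[2-bromo-4-(methoxymethoxy)-3-prenylphenyl]-3-(tert-butyldimethylsilyloxy)-1-[4-(methoxymethoxy)-3-prenylphenyl]propan-1-ol (both C3 epimers)
Conditions: (R)-1-methyl-3,3-diphenyltetrahydro-1H,3H-pyrrolo[1,2-c][1,3,2]oxazaborole [(R)-2-methyl-CBS-oxazaborolidine] (20 mol%), catecholborane, toluene, −78 → −40 °C; then MeOH, aq. NaOH wash
Reagents that add atoms: none
Why: Corey–Bakshi–Shibata reduction; the ketone should bind the ring boron with the aryl group in the large-group position, and hydride from the nitrogen-bound borane should reach the Re face, which gives the (S) carbinol (the (R) catalyst gives the (S) alcohol in the acetophenone model, and the CIP order O > aryl > CH2 is the same here). The stereocentre is set by the catalyst for both epimers of 15. Catecholborane is used because it does not hydroborate the trisubstituted prenyl alkenes at low temperature.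

Step 9
Reactants: 16 (1S)-3-[2-bromo-4-(methoxymethoxy)-3-prenylphenyl]-3-(tert-butyldimethylsilyloxy)-1-[4-(methoxymethoxy)-3-prenylphenyl]propan-1-ol (both C3 epimers)
Product: 17 (2S)-4-(tert-butyldimethylsilyloxy)-7,4'-bis(methoxymethoxy)-8,3'-diprenylflavan (both C4 epimers)
Conditions: Pd(OAc)2 (5 mol%), 2-(di-tert-butylphosphino)-1,1'-binaphthyl (6 mol%), Cs2CO3, toluene, 70 °C
Reagents that add atoms: none
Why: Buchwald–Hartwig-type palladium-catalysed intramolecular aryl etherification of a secondary alcohol, a known route to chromans. Pd(OAc)2 is reduced in situ to a zerovalent palladium monophosphine complex that inserts into the C8a–Br bond; Cs2CO3 deprotonates the coordinated C2 hydroxyl to give a seven-membered aryl palladium alkoxide, and C–O reductive elimination forms O1–C8a. Ring C is thus closed as a six-membered ring by reductive elimination from that palladacycle, not by substitution at carbon. No stereocentre is created: the C2–O and C2–H bonds are never broken, so the (S) configuration from step 8 is carried over, and both C4 epimers should cyclise to silyloxy flavans that converge in step 11. The step needs reductive elimination to outrun β-hydride elimination from the benzylic alkoxide; the bulky, electron-rich di-tert-butyl biaryl phosphine and the two ortho substituents flanking the metal (the C8 prenyl group and the tether) both favour C–O reductive elimination. The substrate secures chemoselectivity: the C4 oxygen is silylated and could in any case only close a four-membered ring, no C3–H is acidified by a carbonyl, and insertion of the C8 prenyl alkene would require a four-membered or a 5-endo ring. The weak heterogeneous base in toluene should leave the MOM ethers, the silyl ether and the alkenes untouched.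

Step 10
Reactants: 17 (2S)-4-(tert-butyldimethylsilyloxy)-7,4'-bis(methoxymethoxy)-8,3'-diprenylflavan (both C4 epimers)
Product: 18 (2S)-7,4'-bis(methoxymethoxy)-8,3'-diprenylflavan-4-ol (both C4 epimers)
Conditions: n-Bu4NF, THF, 0 °C → rt
Reagents that add atoms: none
Why: Fluoride-mediated desilylation driven by the Si–F bond. The acetals, the aryl ether and the alkenes are inert to fluoride, and without a C4 carbonyl ring C cannot open at C2.

Step 11
Reactants: 18 (2S)-7,4'-bis(methoxymethoxy)-8,3'-diprenylflavan-4-ol (both C4 epimers)
Product: 19 (2S)-7,4'-bis(methoxymethoxy)-8,3'-diprenylflavanone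
Conditions: Pr4N[RuO4] (TPAP, 5 mol%), N-methylmorpholine N-oxide, 4 Å molecular sieves, CH2Cl2, rt
Reagents that add atoms: none
Why: Ley–Griffith oxidation of a secondary benzylic alcohol to the aryl ketone under neutral conditions; both C4 epimers give the same ketone. No base is present, so retro-oxa-Michael opening at C2 is not expected, and the trisubstituted alkenes are not attacked.

Step 12
Reactants: 19 (2S)-7,4'-bis(methoxymethoxy)-8,3'-diprenylflavanone
Product: 20 glabrol [(2S)-7,4'-dihydroxy-8,3'-diprenylflavanone]
Conditions: 3 M aq. HCl, MeOH, rt → 40 °C
Reagents that add atoms: none
Why: Acid-catalysed acetal solvolysis (transacetalisation to dimethoxymethane) of the two aryl MOM ethers. Acetal oxygen is protonated far more readily than a trisubstituted alkene, so brief treatment at low temperature should free both phenols before prenyl cyclisation or acid-mediated ring opening at C2 sets in.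

## Compound list

1 | 2-bromo-4-hydroxybenzaldehyde | O=Cc1ccc(O)cc1Br | starting material
2 | 2-bromo-4-(methoxymethoxy)benzaldehyde | COCOc1ccc(C=O)c(Br)c1 | intermediate
3 | 2-bromo-1-(dimethoxymethyl)-4-(methoxymethoxy)benzene | COCOc1ccc(C(OC)OC)c(Br)c1 | intermediate
4 | prenyl bromide (1-bromo-3-methylbut-2-ene) | CC(C)=CCBr | starting material
5 | [2-bromo-3-(dimethoxymethyl)-6-(methoxymethoxy)phenyl]lithium | [Li]c1c(OCOC)ccc(C(OC)OC)c1Br | intermediate (not isolated)
6 | [2-bromo-3-(dimethoxymethyl)-6-(methoxymethoxy)phenyl]copper | [Cu]c1c(OCOC)ccc(C(OC)OC)c1Br | intermediate (not isolated)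
7 | 2-bromo-1-(dimethoxymethyl)-4-(methoxymethoxy)-3-prenylbenzene | CC(C)=CCc1c(OCOC)ccc(C(OC)OC)c1Br | intermediate (not isolated)
8 | 2-bromo-4-(methoxymethoxy)-3-prenylbenzaldehyde | CC(C)=CCc1c(OCOC)ccc(C=O)c1Br | intermediate
9 | 3'-bromo-4'-hydroxyacetophenone | CC(=O)c1ccc(O)c(Br)c1 | starting material
10 | 1-[3-bromo-4-(methoxymethoxy)phenyl]ethanone | CC(=O)c1ccc(OCOC)c(Br)c1 | intermediate
11 | tributyl(3-methylbut-2-en-1-yl)stannane | CCCC[Sn](CCCC)(CCCC)CC=C(C)C | starting material
12 | 1-[4-(methoxymethoxy)-3-prenylphenyl]ethanone | CC(=O)c1ccc(OCOC)c(CC=C(C)C)c1 | intermediate
13 | lithium 1-[4-(methoxymethoxy)-3-prenylphenyl]ethen-1-olate | [Li]OC(=C)c1ccc(OCOC)c(CC=C(C)C)c1 | intermediate (not isolated)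
14 | rac-3-[2-bromo-4-(methoxymethoxy)-3-prenylphenyl]-3-hydroxy-1-[4-(methoxymethoxy)-3-prenylphenyl]propan-1-one | CC(C)=CCc1cc(C(=O)CC(O)c2ccc(OCOC)c(CC=C(C)C)c2Br)ccc1OCOC | intermediate
15 | rac-3-[2-bromo-4-(methoxymethoxy)-3-prenylphenyl]-3-(tert-butyldimethylsilyloxy)-1-[4-(methoxymethoxy)-3-prenylphenyl]propan-1-one | CC(C)=CCc1cc(C(=O)CC(O[Si](C)(C)C(C)(C)C)c2ccc(OCOC)c(CC=C(C)C)c2Br)ccc1OCOC | intermediate
16 | (1S)-3-[2-bromo-4-(methoxymethoxy)-3-prenylphenyl]-3-(tert-butyldimethylsilyloxy)-1-[4-(methoxymethoxy)-3-prenylphenyl]propan-1-ol, both C3 epimers | CC(C)=CCc1cc([C@@H](O)CC(O[Si](C)(C)C(C)(C)C)c2ccc(OCOC)c(CC=C(C)C)c2Br)ccc1OCOC | intermediate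
17 | (2S)-4-(tert-butyldimethylsilyloxy)-7,4'-bis(methoxymethoxy)-8,3'-diprenylflavan, both C4 epimers | CC(C)=CCc1cc([C@@H]2CC(O[Si](C)(C)C(C)(C)C)c3ccc(OCOC)c(CC=C(C)C)c3O2)ccc1OCOC | intermediate
18 | (2S)-7,4'-bis(methoxymethoxy)-8,3'-diprenylflavan-4-ol, both C4 epimers | CC(C)=CCc1cc([C@@H]2CC(O)c3ccc(OCOC)c(CC=C(C)C)c3O2)ccc1OCOC | intermediate
19 | (2S)-7,4'-bis(methoxymethoxy)-8,3'-diprenylflavanone | CC(C)=CCc1cc([C@@H]2CC(=O)c3ccc(OCOC)c(CC=C(C)C)c3O2)ccc1OCOC | intermediate
20 | glabrol, (2S)-7,4'-dihydroxy-8,3'-diprenylflavanone | CC(C)=CCc1cc([C@@H]2CC(=O)c3ccc(O)c(CC=C(C)C)c3O2)ccc1O | target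

## Step count and least certain steps

Total step count: 12. Longest linear sequence: 10 (steps 1, 2, 3, 6, 7, 8, 9, 10, 11, 12); the ring B branch (steps 4 and 5) joins at step 6.

**Step 9 (key step).** The most likely failure is β-hydride elimination from the benzylic palladium alkoxide. This would oxidise the carbinol, reduce the aryl bromide and destroy the stereocentre. It is favoured here because the C–Br bond is flanked by two ortho substituents, which slows alkoxide binding. Carbonate-induced migration of the silyl group between the two chain oxygens is a second risk; a bulkier silyl group would be the simple remedy for that. The fallback changes the metal and the mechanism: from 16, an Ullmann-type etherification with CuI, 3,4,7,8-tetramethyl-1,10-phenanthroline and Cs2CO3 in toluene at 110 °C should give 17 directly. Alkoxides of monovalent copper are far less prone to β-hydride loss. No compound outside the list is formed (F0).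

**Step 3.** Two processes threaten it: loss of lithium bromide from the ortho-bromo aryllithium (aryne formation) while the mixture warms for transmetalation and allylation, and attack of the aryl-metal at the tertiary terminus of the allylic bromide (allylic transposition). The fallback separates metalation from carbon–carbon bond formation. From 3, the cold lithiation is quenched at once with I2 at −78 °C to give 2-bromo-1-(dimethoxymethyl)-3-iodo-4-(methoxymethoxy)benzene F1. A Stille coupling of F1 with 11 (Pd(PPh3)4, CuI co-catalyst, DMF, 60 °C) should occur at the carbon–iodine bond in preference to the carbon–bromine bond and give 7, where the route is rejoined before the acid hydrolysis to 8.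

**Step 8.** The most likely problem is poor facial selectivity for one of the two epimers of 15, a mismatched pairing between the catalyst and the neighbouring silyloxy centre. It would show as eroded enantiopurity at C2 once C4 is oxidised. The fallback is a Noyori–Ikariya asymmetric transfer hydrogenation from 15 to 16 with RuCl(p-cymene)[(S,S)-TsDPEN] in HCO2H/Et3N. Its outer-sphere hydride transfer is indifferent to alkenes and aryl bromides, and the acetophenone model predicts the (S) alcohol. No compound outside the list is formed (F0).

**Step 12.** Acid may promote addition of each freed phenol across its neighbouring prenyl alkene (chroman ring formation) and ring opening at C2 with loss of configuration. Both become competitive if the second acetal cleaves slowly. The fallback avoids protic acid: from 19, trimethylsilyl trifluoromethanesulfonate and 2,2'-bipyridyl in CH3CN at 0 °C should exchange both aryl MOM ethers for silyl ethers, giving (2S)-8,3'-diprenyl-7,4'-bis(trimethylsilyloxy)flavanone F4. Neutral aqueous methanol should then hydrolyse F4 to 20.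

**Step 5.** The risk is allylic transposition during transmetalation, which would place the aryl group on the tertiary carbon, or migration of the alkene into conjugation with the ring. The fallback replaces the cross-coupling by the cuprate allylation used on ring A. From 10, the ketone is masked with 1,2-bis(trimethylsilyloxy)ethane and catalytic trimethylsilyl trifluoromethanesulfonate (CH2Cl2, −78 °C) as 2-[3-bromo-4-(methoxymethoxy)phenyl]-2-methyl-1,3-dioxolane F2. Bromine–lithium exchange (n-BuLi, THF, −78 °C), CuBr·SMe2 and 4 should then give 2-[4-(methoxymethoxy)-3-prenylphenyl]-2-methyl-1,3-dioxolane F3. PPTS in wet acetone returns the ketone 12.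

## Further compounds

F0 | step 9 | none | none
F1 | step 3 | 2-bromo-1-(dimethoxymethyl)-3-iodo-4-(methoxymethoxy)benzene | COCOc1ccc(C(OC)OC)c(Br)c1I
F0 | step 8 | none | none
F4 | step 12 | (2S)-8,3'-diprenyl-7,4'-bis(trimethylsilyloxy)flavanone | CC(C)=CCc1cc([C@@H]2CC(=O)c3ccc(O[Si](C)(C)C)c(CC=C(C)C)c3O2)ccc1O[Si](C)(C)C
F2 | step 5 | 2-[3-bromo-4-(methoxymethoxy)phenyl]-2-methyl-1,3-dioxolane | CC1(OCCO1)c1ccc(OCOC)c(Br)c1
F3 | step 5 | 2-[4-(methoxymethoxy)-3-prenylphenyl]-2-methyl-1,3-dioxolane | CC1(OCCO1)c1ccc(OCOC)c(CC=C(C)C)c1
A1 | alternative 1 | (2S)-7-(methoxymethoxy)-2-[4-(pivaloyloxy)-3-prenylphenyl]-8-prenyl-2,3,5,6-tetrahydro-4H-chromen-4-one | CC(C)=CCc1cc([C@@H]2CC(=O)C3=C(O2)C(CC=C(C)C)=C(OCOC)CC3)ccc1OC(=O)C(C)(C)C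
A2 | alternative 1 | 4-(methoxymethoxy)-3-prenyl-2-(trimethylsilyloxy)-1-[1-(trimethylsilyloxy)vinyl]cyclohexa-1,3-diene | C=C(O[Si](C)(C)C)C1=C(O[Si](C)(C)C)C(CC=C(C)C)=C(OCOC)CC1
A3 | alternative 1 | 4-formyl-2-prenylphenyl pivalate | CC(C)=CCc1cc(C=O)ccc1OC(=O)C(C)(C)C
A4 | alternative 1 | 2-prenylcyclohexane-1,3-dione | CC(C)=CCC1C(=O)CCCC1=O
A5 | alternative 2 | (2S)-4-(tert-butyldimethylsilyloxy)-2-[4-(methoxymethoxy)-3-prenylphenyl]-7-(2-methylbut-3-en-2-yloxy)-2H-chromene | CC(C)=CCc1cc([C@@H]2C=C(O[Si](C)(C)C(C)(C)C)c3ccc(OC(C)(C)C=C)cc3O2)ccc1OCOC
A6 | alternative 2 | tert-butyl(dimethyl){1-[2-{[(1S)-1-[4-(methoxymethoxy)-3-prenylphenyl]prop-2-en-1-yl]oxy}-4-(2-methylbut-3-en-2-yloxy)phenyl]vinyloxy}silane | C=C(O[Si](C)(C)C(C)(C)C)c1ccc(OC(C)(C)C=C)cc1O[C@@H](C=C)c1ccc(OCOC)c(CC=C(C)C)c1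
A7 | alternative 2 | 1-[2-hydroxy-4-(2-methylbut-3-en-2-yloxy)phenyl]ethanone | CC(=O)c1ccc(OC(C)(C)C=C)cc1O
A8 | alternative 2 | methyl (E)-3-[4-(methoxymethoxy)-3-prenylphenyl]prop-2-en-1-yl carbonate | COC(=O)OC/C=C/c1ccc(OCOC)c(CC=C(C)C)c1
A9 | alternative 3 | (S)-7-O-methoxymethyl-4'-O-pivaloylglabrol | CC(C)=CCc1cc([C@@H]2CC(=O)c3ccc(OCOC)c(CC=C(C)C)c3O2)ccc1OC(=O)C(C)(C)C
A10 | alternative 3 | (S)-4-[4-(pivaloyloxy)-3-prenylphenyl]oxetan-2-one | CC(C)=CCc1cc([C@@H]2CC(=O)O2)ccc1OC(=O)C(C)(C)C
A11 | alternative 3 | 1-bromo-2-fluoro-4-(methoxymethoxy)-3-prenylbenzene | CC(C)=CCc1c(OCOC)ccc(Br)c1F
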